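**Retrosynthetic overview**
1. Target 40 comes from oxidation of primary alcohol 38. The two-carbon linker between dioxane C6 and decalin C2 is cut in its middle: Wittig reaction of 6-formyl-1,2-dioxane 17 with the decalinylmethyl ylide from 34, then diimide.
2. The 1,2-dioxane (O1–O2–C3–C4–C5–C6) is closed through the O1–C6 bond. The plan rests on the quaternary peroxide carbon C6 (methyl, O1, ring C5, linker CH2): with the first linker carbon it maps onto C3/C2 of geraniol, so an asymmetric epoxide opened with inversion by the C3 hydroperoxide fixes it.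
3. Hydroperoxide 14 comes from SN2 displacement of a secondary mesylate by H2O2, the mesylate from an Evans syn aldol on epoxy aldehyde 5, and 5 from geraniol (Sharpless epoxidation, ozonolysis).
4. Phosphonium salt 34 comes from enol triflate 31 (carbonylation), 31 from the anionic oxy-Cope rearrangement of bicyclo[2.2.2]octenyl carbinol 28, and 28 from an asymmetric Diels–Alder reaction of 1-methylcyclohexa-1,3-diene with acrolein.
5. Ring order: bicyclo[2.2.2]octene (step 14), then both six-membered carbocycles of the cis-decalin at once (step 18); separately the 1,2-dioxane (step 9); the fragments are joined in step 22.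

Key step: step 9

Remark 1: the heterocycle is numbered O1, O2, C3 (the CH carrying the propanoate-derived arm), C4, C5, C6 (the methyl-bearing quaternary carbon) throughout; CIP descriptors at C6 change with the linker substituent although the geometry does not.
Remark 2: the alkene formed in step 22 is expected as an E/Z mixture and is written without geometry, because it is saturated in step 23.

**Fragment A: the 6-formyl-1,2-dioxane (steps 1–11)**

Step 1
Reactants: 1 geraniol
Product: 2 (2R,3R)-2,3-epoxygeraniol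
Conditions: Ti(OiPr)4 (5 mol%), D-(−)-diethyl tartrate (6 mol%), t-BuOOH (2 equiv), 4 Å sieves, CH2Cl2, −20 °C
Reagents that add atoms: tert-butyl hydroperoxide, CC(C)(C)OO
Why: Sharpless asymmetric epoxidation of the allylic alcohol; the D-tartrate complex should deliver oxygen to the face that gives the (2R,3R)-epoxide, and the remote 6,7-alkene, which has no directing hydroxyl, is left alone.

Step 2
Reactants: 2 (2R,3R)-2,3-epoxygeraniol
Product: 3 TBS ether of 2
Conditions: TBSCl, imidazole, DMF, 0 °C → rt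
Reagents that add atoms: tert-butyldimethylsilyl chloride, CC(C)(C)[Si](C)(C)Cl
Why: Standard silylation of a primary alcohol; the epoxide is inert to imidazole at this temperature.

Step 3
Reactants: 3 TBS ether of 2
Product: 5 3-[(2R,3R)-3-({[tert-butyl(dimethyl)silyl]oxy}methyl)-2-methyloxiran-2-yl]propanal, via secondary ozonide 4 (not isolated)
Conditions: O3, CH2Cl2, −78 °C; then PPh3, −78 °C → rt
Reagents that add atoms: ozone, [O-][O+]=O
Why: Ozonolysis with reductive work-up cleaves the only remaining alkene to the aldehyde and acetone; epoxide and silyl ether do not react with ozone.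

Step 4
Reactants: 5 epoxy aldehyde; 6 (4R)-4-benzyl-3-propanoyl-1,3-oxazolidin-2-one; 7 hydrogen peroxide (oxidative work-up only)
Product: 10 syn-aldol adduct (4R)-4-benzyl-3-[(2R,3S)-5-[(2R,3R)-3-({[tert-butyl(dimethyl)silyl]oxy}methyl)-2-methyloxiran-2-yl]-3-hydroxy-2-methylpentanoyl]-1,3-oxazolidin-2-one, via boron Z-enolate 8 (not isolated), via boron aldolate 9 (not isolated)
Conditions: 6, Bu2BOTf, iPr2NEt, CH2Cl2, −78 → 0 °C; then 5, −78 → 0 °C; then pH 7 buffer, MeOH, 30% aq. H2O2 (7), 0 °C
Reagents that add atoms: none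
Why: Evans syn aldol reaction; the Z-boron enolate reacts through a closed chair transition state on the face left open by the benzyl group of the (R)-auxiliary, which should set the (2R)-methyl and (3S)-hydroxyl centres (later the acid α-carbon and, after inversion, dioxane C3).

Step 5
Reactants: 10 syn-aldol adduct
Product: 11 (2S,3S)-5-[(2R,3R)-3-({[tert-butyl(dimethyl)silyl]oxy}methyl)-2-methyloxiran-2-yl]-2-methylpentane-1,3-diol
Conditions: LiBH4, MeOH (1 equiv), THF, 0 °C
Reagents that add atoms: none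
Why: Reductive cleavage of the N-acyl oxazolidinone by borohydride gives the primary alcohol without touching the α-stereocentre; the trisubstituted epoxide is not opened by LiBH4 at 0 °C.

Step 6
Reactants: 11 diol
Product: 12 (2S,3S)-1-{[tert-butyl(diphenyl)silyl]oxy}-5-[(2R,3R)-3-({[tert-butyl(dimethyl)silyl]oxy}methyl)-2-methyloxiran-2-yl]-2-methylpentan-3-ol
Conditions: TBDPSCl, imidazole, CH2Cl2, 0 °C
Reagents that add atoms: tert-butyl(chloro)diphenylsilane, CC(C)(C)[Si](Cl)(c1ccccc1)c1ccccc1
Why: The bulky silyl chloride selects the primary over the hindered secondary hydroxyl of the 1,3-diol.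

Step 7
Reactants: 12 secondary alcohol
Product: 13 (2S,3S)-methanesulfonate of 12
Conditions: MsCl, Et3N, CH2Cl2, 0 °C
Reagents that add atoms: methanesulfonyl chloride, CS(=O)(=O)Cl
Why: Sulfonylation at oxygen activates the carbinol carbon with retention of configuration.

Step 8
Reactants: 13 mesylate; 7 hydrogen peroxide
Product: 14 hydroperoxide tert-butyl{[(2S,3R)-5-[(2R,3R)-3-({[tert-butyl(dimethyl)silyl]oxy}methyl)-2-methyloxiran-2-yl]-3-hydroperoxy-2-methylpentyl]oxy}diphenylsilane
Conditions: 50% aq. H2O2 (excess), KOH, MeOH/THF, 0 °C → rt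
Reagents that add atoms: none
Why: SN2 displacement of a secondary alkyl methanesulfonate by the strongly nucleophilic hydroperoxide anion goes with inversion, turning the syn aldol carbinol (3S) into the (3R)-hydroperoxide that is anti to the methyl-bearing carbon; the trisubstituted epoxide is a much poorer electrophile under base.

Step 9
Reactants: 14 hydroperoxy epoxide
Product: 15 1,2-dioxane with C6 bearing methyl and the (1R)-2-{[tert-butyl(dimethyl)silyl]oxy}-1-hydroxyethyl group and C3 bearing the (2S)-1-{[tert-butyl(diphenyl)silyl]oxy}propan-2-yl group (C3 R; C6 S)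
Conditions: camphor-10-sulfonic acid (10 mol%), CH2Cl2, 0 °C → rt
Reagents that add atoms: none
Why: The sulfonic acid protonates the epoxide oxygen, and the terminal oxygen of the C3 hydroperoxide attacks the tertiary epoxide carbon from the backside, forming the O1–C6 bond as the epoxide C–O bond at that carbon breaks and leaving the former epoxide oxygen as the secondary alcohol on the linker carbon. The closest known reaction type is the acid-promoted intramolecular opening of epoxides by hydroperoxides to 1,2-dioxanes. The one ring formed, the 1,2-dioxane, closes in the 6-exo-tet mode; 7-endo attack at the secondary epoxide carbon is disfavoured by ring size, by the poorer cation-stabilising ability of that carbon and by the inductive pull of the adjacent silyloxymethyl group. The new stereocentre C6 is controlled only by the configuration of the epoxide carbon set in step 1, which is inverted by the anti opening, so no conformational preference of the forming ring is needed; C3 and the side-chain methine are spectators. The step needs Markovnikov regiochemistry and clean inversion without a free tertiary cation, which the short tether, the non-nucleophilic solvent and the low temperature should secure, and both silyl ethers should survive catalytic acid in the absence of an alcohol.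

Step 10
Reactants: 15 dioxane alcohol
Product: 16 diol, C6 bearing methyl and the (1R)-1,2-dihydroxyethyl group (C3 R; C6 S)
Conditions: camphor-10-sulfonic acid (10 mol%), MeOH/CH2Cl2 (1:1), 0 °C
Reagents that add atoms: none
Why: Acid-catalysed methanolysis removes the primary TBS ether much faster than the primary TBDPS ether, and the dialkyl peroxide is stable to dilute acid.

Step 11
Reactants: 16 diol
Product: 17 6-formyl-1,2-dioxane, C6 bearing methyl and CHO and C3 bearing the (2S)-1-{[tert-butyl(diphenyl)silyl]oxy}propan-2-yl group (C3 R; C6 S)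
Conditions: NaIO4, THF/pH 7 buffer, 0 °C → rt
Reagents that add atoms: none
Why: Periodate glycol cleavage removes the terminal carbon as formaldehyde and leaves the aldehyde on quaternary C6, which has no α-hydrogen and cannot epimerise.

**Fragment B: the cis-decalin phosphonium salt (steps 12–21)**

Step 12
Reactants: 18 3-methylcyclohex-2-en-1-one
Product: 19 p-toluenesulfonylhydrazone of 18
Conditions: TsNHNH2, MeOH, rt
Reagents that add atoms: p-toluenesulfonohydrazide, Cc1ccc(cc1)S(=O)(=O)NN
Why: Condensation of a ketone with a sulfonyl hydrazide.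

Step 13
Reactants: 19 tosylhydrazone
Product: 21 1-methylcyclohexa-1,3-diene, via vinyllithium 20 (not isolated)
Conditions: MeLi (2.2 equiv), Et2O, 0 °C → rt; then H2O
Reagents that add atoms: none
Why: Shapiro reaction; the dianion formed by N–H and α'-C–H deprotonation loses sulfinate and N2 to give the vinyllithium, whose protonation should give the homoannular diene with the methyl group at a diene terminus.

Step 14
Reactants: 21 1-methylcyclohexa-1,3-diene; 22 acrolein
Product: 23 (1R,2R,4R)-1-methylbicyclo[2.2.2]oct-5-ene-2-carbaldehyde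
Conditions: (5S)-5-benzyl-2,2,3-trimethylimidazolidin-4-one hydrochloride (10 mol%), MeCN/H2O (95:5), rt
Reagents that add atoms: none
Why: Iminium-catalysed asymmetric Diels–Alder reaction; the benzyl group of the catalyst blocks one face of the E-iminium ion so that the diene should add endo to the open face, the unsubstituted diene terminus bonding to the β-carbon ("ortho" regiochemistry), and the minor exo adduct is removed by chromatography because it would give the enantiomeric ketone in step 15.

Step 15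
Reactants: 23 bicyclic aldehyde
Product: 24 (1R,4R)-1-methylbicyclo[2.2.2]oct-5-en-2-one
Conditions: O2 (1 atm), Cu(OAc)2 (5 mol%), 2,2'-bipyridine, DABCO, DMF, 40 °C
Reagents that add atoms: dioxygen, O=O
Why: Aerobic oxidative deformylation of an α-branched aldehyde catalysed by divalent copper (α-oxygenation, then dioxetane-type cleavage) removes the formyl carbon as formic acid and leaves C2 as the ketone without touching the bridgehead stereocentres.

Step 16
Reactants: 24 bicyclic ketone
Product: 26 (1R,4S)-1,3,3-trimethylbicyclo[2.2.2]oct-5-en-2-one, via 3-monomethyl ketone 25 (not isolated)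
Conditions: KOtBu (2.5 equiv), MeI (excess), THF, 0 °C → rt
Reagents that add atoms: iodomethane, CI
Why: Exhaustive enolate alkylation; only C3 can enolise because C1 is a quaternary bridgehead, so methylation stops at the gem-dimethyl ketone.

Step 17
Reactants: 26 trimethyl ketone; 27 isopropenylmagnesium bromide
Product: 28 (1R,2S,4S)-1,3,3-trimethyl-2-(prop-1-en-2-yl)bicyclo[2.2.2]oct-5-en-2-ol (isopropenyl syn to the C5=C6 bridge)
Conditions: CeCl3 (anhydrous), THF, −78 → 0 °C; aq. NH4Cl
Reagents that add atoms: none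
Why: Organocerium 1,2-addition to a hindered, non-enolisable ketone; attack from the face flanked by the flat etheno bridge, not the ethano bridge, should place the isopropenyl group syn to the alkene, as the rearrangement requires.

Step 18
Reactants: 28 tertiary carbinol
Product: 31 (4aR,8aS)-1,1,3,6-tetramethyl-1,4,4a,7,8,8a-hexahydronaphthalen-2-yl trifluoromethanesulfonate, via potassium alkoxide 29 (not isolated), via potassium enolate 30 (not isolated)
Conditions: KH, 18-crown-6, THF, rt → 50 °C; then PhNTf2, −78 °C → rt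
Reagents that add atoms: N-phenylbis(trifluoromethanesulfonimide), O=S(=O)(N(c1ccccc1)S(=O)(=O)C(F)(F)F)C(F)(F)F
Why: Anionic oxy-Cope rearrangement through the boat transition state enforced by the bicycle breaks C1–C2 and bonds the isopropenyl CH2 to C5 on the face toward the former C2 bridge, so the ring fusion is cis, bridgehead C4 becomes C8a and C5 becomes C4a; the regiodefined tetrasubstituted enolate is then O-sulfonylated.

Step 19
Reactants: 31 enol triflate
Product: 32 methyl (4aR,8aS)-1,1,3,6-tetramethyl-1,4,4a,7,8,8a-hexahydronaphthalene-2-carboxylate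
Conditions: Pd(OAc)2 (5 mol%), 1,1'-bis(diphenylphosphino)ferrocene (10 mol%), Et3N, CO (1 atm), MeOH/DMF, 60 °C
Reagents that add atoms: carbon monoxide, [C-]#[O+]; methanol, CO
Why: Palladium-catalysed alkoxycarbonylation of an enol triflate (oxidative addition to zerovalent palladium, CO insertion, methanolysis), known for hindered cyclohexenyl triflates flanked by a quaternary carbon.

Step 20
Reactants: 32 methyl ester
Product: 33 [(4aR,8aS)-1,1,3,6-tetramethyl-1,4,4a,7,8,8a-hexahydronaphthalen-2-yl]methanol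
Conditions: iBu2AlH (2.5 equiv), CH2Cl2, −78 → 0 °C; aq. potassium sodium tartrate
Reagents that add atoms: none
Why: 1,2-Reduction of the unsaturated ester to the allylic alcohol by the aluminium hydride.

Step 21
Reactants: 33 allylic alcohol
Product: 34 {[(4aR,8aS)-1,1,3,6-tetramethyl-1,4,4a,7,8,8a-hexahydronaphthalen-2-yl]methyl}triphenylphosphonium bromide
Conditions: Ph3P·HBr, MeCN, rt → 50 °C
Reagents that add atoms: triphenylphosphine hydrobromide, c1ccc(cc1)[PH+](c1ccccc1)c1ccccc1.[Br-]
Why: Direct conversion of an allylic alcohol to its phosphonium salt with the phosphine hydrobromide, as practised on cyclogeranyl-type alcohols; the bulky phosphine should take the primary terminus of the allylic system.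

**Union and end game (steps 22–25)**

Step 22
Reactants: 34 phosphonium bromide; 17 6-formyl-1,2-dioxane
Product: 36 diene tert-butyl{(2S)-2-[(3R,6S)-6-methyl-6-{2-[(4aR,8aS)-1,1,3,6-tetramethyl-1,4,4a,7,8,8a-hexahydronaphthalen-2-yl]ethenyl}-1,2-dioxan-3-yl]propoxy}diphenylsilane, via phosphonium ylide 35 (not isolated)
Conditions: NaN(SiMe3)2, THF, −78 → 0 °C; then 17, −78 °C → rt
Reagents that add atoms: none
Why: Wittig olefination of the non-enolisable aldehyde by the allylic ylide forms the linker C=C; the dialkyl peroxide is inert to the ylide and to phosphine oxide, and the alkene geometry does not matter.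

Step 23
Reactants: 36 diene
Product: 37 tert-butyl{(2S)-2-[(3R,6R)-6-methyl-6-{2-[(4aR,8aS)-1,1,3,6-tetramethyl-1,4,4a,7,8,8a-hexahydronaphthalen-2-yl]ethyl}-1,2-dioxan-3-yl]propoxy}diphenylsilane
Conditions: KO2CN=NCO2K (excess), AcOH, MeOH/CH2Cl2, 0 °C → rt
Reagents that add atoms: none
Why: Diimide reduction; concerted hydrogen transfer should saturate the 1,2-disubstituted alkene much faster than the tri- and tetrasubstituted ring alkenes and does not cleave the O–O bond.

Step 24
Reactants: 37 silyl ether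
Product: 38 (2S)-2-[(3R,6R)-6-methyl-6-{2-[(4aR,8aS)-1,1,3,6-tetramethyl-1,4,4a,7,8,8a-hexahydronaphthalen-2-yl]ethyl}-1,2-dioxan-3-yl]propan-1-ol
Conditions: HF·pyridine, pyridine/THF, 0 °C → rt
Reagents that add atoms: none
Why: Fluoride-driven cleavage of the Si–O bond under buffered conditions that leave the peroxide and both alkenes intact.

Step 25
Reactants: 38 primary alcohol
Product: 40 target acid (2R)-2-[(3R,6R)-6-methyl-6-{2-[(4aR,8aS)-1,1,3,6-tetramethyl-1,4,4a,7,8,8a-hexahydronaphthalen-2-yl]ethyl}-1,2-dioxan-3-yl]propanoic acid, via aldehyde 39 (not isolated)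
Conditions: TEMPO (20 mol%), PhI(OAc)2 (2.2 equiv), MeCN/pH 7 buffer, 0 °C → rt
Reagents that add atoms: water, O
Why: Oxoammonium-mediated oxidation of the primary alcohol to the aldehyde and, through its hydrate, to the acid under near-neutral conditions that should not epimerise the α-carbon or open the β-peroxy unit.

**Compound list**
1 | geraniol, (2E)-3,7-dimethylocta-2,6-dien-1-ol | CC(C)=CCC/C(C)=C/CO | starting material
2 | (2R,3R)-2,3-epoxygeraniol, [(2R,3R)-3-methyl-3-(4-methylpent-3-en-1-yl)oxiran-2-yl]methanol | OC[C@H]1O[C@]1(C)CCC=C(C)C | intermediate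
3 | TBS ether of 2, tert-butyl(dimethyl){[(2R,3R)-3-methyl-3-(4-methylpent-3-en-1-yl)oxiran-2-yl]methoxy}silane | CC(C)(C)[Si](C)(C)OC[C@H]1O[C@]1(C)CCC=C(C)C | intermediate
4 | secondary ozonide of 3 (5,5-dimethyl-1,2,4-trioxolan-3-yl end group, epimers at the trioxolane carbon) | CC(C)(C)[Si](C)(C)OC[C@H]1O[C@]1(C)CCC1OOC(C)(C)O1 | intermediate
5 | 3-[(2R,3R)-3-({[tert-butyl(dimethyl)silyl]oxy}methyl)-2-methyloxiran-2-yl]propanal | CC(C)(C)[Si](C)(C)OC[C@H]1O[C@]1(C)CCC=O | intermediate
6 | (4R)-4-benzyl-3-propanoyl-1,3-oxazolidin-2-one | CCC(=O)N1[C@H](Cc2ccccc2)COC1=O | starting material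
7 | hydrogen peroxide | OO | starting material
8 | (Z)-dibutylboron enolate of 6 | C/C=C(\OB(CCCC)CCCC)N1[C@H](Cc2ccccc2)COC1=O | intermediate
9 | O-dibutylboron aldolate of 10 | CC(C)(C)[Si](C)(C)OC[C@H]1O[C@]1(C)CC[C@H](OB(CCCC)CCCC)[C@@H](C)C(=O)N1[C@H](Cc2ccccc2)COC1=O | intermediate
10 | (4R)-4-benzyl-3-[(2R,3S)-5-[(2R,3R)-3-({[tert-butyl(dimethyl)silyl]oxy}methyl)-2-methyloxiran-2-yl]-3-hydroxy-2-methylpentanoyl]-1,3-oxazolidin-2-one | CC(C)(C)[Si](C)(C)OC[C@H]1O[C@]1(C)CC[C@H](O)[C@@H](C)C(=O)N1[C@H](Cc2ccccc2)COC1=O | intermediate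
11 | (2S,3S)-5-[(2R,3R)-3-({[tert-butyl(dimethyl)silyl]oxy}methyl)-2-methyloxiran-2-yl]-2-methylpentane-1,3-diol | CC(C)(C)[Si](C)(C)OC[C@H]1O[C@]1(C)CC[C@H](O)[C@@H](C)CO | intermediate
12 | (2S,3S)-1-{[tert-butyl(diphenyl)silyl]oxy}-5-[(2R,3R)-3-({[tert-butyl(dimethyl)silyl]oxy}methyl)-2-methyloxiran-2-yl]-2-methylpentan-3-ol | CC(C)(C)[Si](C)(C)OC[C@H]1O[C@]1(C)CC[C@H](O)[C@@H](C)CO[Si](c1ccccc1)(c1ccccc1)C(C)(C)C | intermediate
13 | (2S,3S)-methanesulfonate of 12 | CC(C)(C)[Si](C)(C)OC[C@H]1O[C@]1(C)CC[C@H](OS(C)(=O)=O)[C@@H](C)CO[Si](c1ccccc1)(c1ccccc1)C(C)(C)C | intermediate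
14 | tert-butyl{[(2S,3R)-5-[(2R,3R)-3-({[tert-butyl(dimethyl)silyl]oxy}methyl)-2-methyloxiran-2-yl]-3-hydroperoxy-2-methylpentyl]oxy}diphenylsilane | CC(C)(C)[Si](C)(C)OC[C@H]1O[C@]1(C)CC[C@@H](OO)[C@@H](C)CO[Si](c2ccccc2)(c2ccccc2)C(C)(C)C | intermediate
15 | 1,2-dioxane: C6 with methyl and (1R)-2-(TBS-oxy)-1-hydroxyethyl, C3 with (2S)-1-(TBDPS-oxy)propan-2-yl; C3 R, C6 S | CC(C)(C)[Si](C)(C)OC[C@@H](O)[C@]1(C)CC[C@H]([C@@H](C)CO[Si](c2ccccc2)(c2ccccc2)C(C)(C)C)OO1 | intermediate
16 | 1,2-dioxane diol: C6 with methyl and (1R)-1,2-dihydroxyethyl, C3 with (2S)-1-(TBDPS-oxy)propan-2-yl; C3 R, C6 S | OC[C@@H](O)[C@]1(C)CC[C@H]([C@@H](C)CO[Si](c2ccccc2)(c2ccccc2)C(C)(C)C)OO1 | intermediate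
17 | 6-formyl-1,2-dioxane: C6 with methyl and CHO, C3 with (2S)-1-(TBDPS-oxy)propan-2-yl; C3 R, C6 S | O=C[C@]1(C)CC[C@H]([C@@H](C)CO[Si](c2ccccc2)(c2ccccc2)C(C)(C)C)OO1 | intermediate
18 | 3-methylcyclohex-2-en-1-one | CC1=CC(=O)CCC1 | starting material
19 | p-toluenesulfonylhydrazone of 18 | CC1=CC(CCC1)=NNS(=O)(=O)c1ccc(C)cc1 | intermediate
20 | (5-methylcyclohexa-1,5-dien-1-yl)lithium | [Li]C1=CCCC(C)=C1 | intermediate
21 | 1-methylcyclohexa-1,3-diene | CC1=CC=CCC1 | intermediate
22 | acrolein | C=CC=O | starting material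
23 | (1R,2R,4R)-1-methylbicyclo[2.2.2]oct-5-ene-2-carbaldehyde | C[C@]12C=C[C@H](CC1)C[C@H]2C=O | intermediate
24 | (1R,4R)-1-methylbicyclo[2.2.2]oct-5-en-2-one | C[C@]12C=C[C@H](CC1)CC2=O | intermediate
25 | 1,3-dimethylbicyclo[2.2.2]oct-5-en-2-one (bridgeheads as in 24, C3 epimers) | C[C@]12C=C[C@H](CC1)C(C)C2=O | intermediate
26 | (1R,4S)-1,3,3-trimethylbicyclo[2.2.2]oct-5-en-2-one | C[C@]12C=C[C@H](CC1)C(C)(C)C2=O | intermediate
27 | isopropenylmagnesium bromide | C=C(C)[Mg]Br | starting material
28 | (1R,2S,4S)-1,3,3-trimethyl-2-(prop-1-en-2-yl)bicyclo[2.2.2]oct-5-en-2-ol | C[C@]12C=C[C@H](CC1)C(C)(C)[C@@]2(O)C(C)=C | intermediate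
29 | potassium alkoxide of 28 | C[C@]12C=C[C@H](CC1)C(C)(C)[C@@]2([O-])C(C)=C.[K+] | intermediate
30 | potassium (4aR,8aS)-1,1,3,6-tetramethyl-1,4,4a,7,8,8a-hexahydronaphthalen-2-olate | CC1=C[C@H]2CC(C)=C([O-])C(C)(C)[C@H]2CC1.[K+] | intermediate
31 | (4aR,8aS)-1,1,3,6-tetramethyl-1,4,4a,7,8,8a-hexahydronaphthalen-2-yl trifluoromethanesulfonate | CC1=C[C@H]2CC(C)=C(OS(=O)(=O)C(F)(F)F)C(C)(C)[C@H]2CC1 | intermediate
32 | methyl (4aR,8aS)-1,1,3,6-tetramethyl-1,4,4a,7,8,8a-hexahydronaphthalene-2-carboxylate | CC1=C[C@H]2CC(C)=C(C(=O)OC)C(C)(C)[C@H]2CC1 | intermediate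
33 | [(4aR,8aS)-1,1,3,6-tetramethyl-1,4,4a,7,8,8a-hexahydronaphthalen-2-yl]methanol | CC1=C[C@H]2CC(C)=C(CO)C(C)(C)[C@H]2CC1 | intermediate
34 | {[(4aR,8aS)-1,1,3,6-tetramethyl-1,4,4a,7,8,8a-hexahydronaphthalen-2-yl]methyl}triphenylphosphonium bromide | CC1=C[C@H]2CC(C)=C(C[P+](c3ccccc3)(c3ccccc3)c3ccccc3)C(C)(C)[C@H]2CC1.[Br-] | intermediate
35 | ylide of 34, {[(4aR,8aS)-1,1,3,6-tetramethyl-1,4,4a,7,8,8a-hexahydronaphthalen-2-yl]methylidene}triphenylphosphorane | CC1=C[C@H]2CC(C)=C(C=P(c3ccccc3)(c3ccccc3)c3ccccc3)C(C)(C)[C@H]2CC1 | intermediate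
36 | tert-butyl{(2S)-2-[(3R,6S)-6-methyl-6-{2-[(4aR,8aS)-1,1,3,6-tetramethyl-1,4,4a,7,8,8a-hexahydronaphthalen-2-yl]ethenyl}-1,2-dioxan-3-yl]propoxy}diphenylsilane (E/Z mixture) | CC1=C[C@H]2CC(C)=C(C=C[C@]3(C)CC[C@H]([C@@H](C)CO[Si](c4ccccc4)(c4ccccc4)C(C)(C)C)OO3)C(C)(C)[C@H]2CC1 | intermediate
37 | tert-butyl{(2S)-2-[(3R,6R)-6-methyl-6-{2-[(4aR,8aS)-1,1,3,6-tetramethyl-1,4,4a,7,8,8a-hexahydronaphthalen-2-yl]ethyl}-1,2-dioxan-3-yl]propoxy}diphenylsilane | CC1=C[C@H]2CC(C)=C(CC[C@]3(C)CC[C@H]([C@@H](C)CO[Si](c4ccccc4)(c4ccccc4)C(C)(C)C)OO3)C(C)(C)[C@H]2CC1 | intermediate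
38 | (2S)-2-[(3R,6R)-6-methyl-6-{2-[(4aR,8aS)-1,1,3,6-tetramethyl-1,4,4a,7,8,8a-hexahydronaphthalen-2-yl]ethyl}-1,2-dioxan-3-yl]propan-1-ol | CC1=C[C@H]2CC(C)=C(CC[C@]3(C)CC[C@H]([C@@H](C)CO)OO3)C(C)(C)[C@H]2CC1 | intermediate
39 | (2R)-2-[(3R,6R)-6-methyl-6-{2-[(4aR,8aS)-1,1,3,6-tetramethyl-1,4,4a,7,8,8a-hexahydronaphthalen-2-yl]ethyl}-1,2-dioxan-3-yl]propanal | CC1=C[C@H]2CC(C)=C(CC[C@]3(C)CC[C@H]([C@@H](C)C=O)OO3)C(C)(C)[C@H]2CC1 | intermediate
40 | (2R)-2-[(3R,6R)-6-methyl-6-{2-[(4aR,8aS)-1,1,3,6-tetramethyl-1,4,4a,7,8,8a-hexahydronaphthalen-2-yl]ethyl}-1,2-dioxan-3-yl]propanoic acid | CC1=C[C@H]2CC(C)=C(CC[C@]3(C)CC[C@H]([C@@H](C)C(=O)O)OO3)C(C)(C)[C@H]2CC1 | target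

**Count and risks**
Total step count: 25. Longest linear sequence: 15 steps (steps 1–11 and 22–25, from geraniol); the decalin branch is 10 steps (12–21) before the union.

Steps most likely to fail:

Step 9 (key step). The protonated epoxide may ionise to a free tertiary cation before the hydroperoxide engages. That would erode the C6 configuration and divert material into hydride-shift carbonyl products or 7-endo closure; acid may also strip the primary TBS ether early. The fallback sets out from mesylate 13 and forms the two C–O bonds of the peroxide in the opposite order. Ethereal H2O2 with catalytic phosphomolybdic acid H3PMo12O40 opens the epoxide of 13 at the tertiary carbon with inversion to the β-hydroxy tertiary hydroperoxide F3. KOtBu in THF/DMF at 0 °C then closes the ring by intramolecular 6-exo-tet SN2 displacement of the secondary mesylate, with inversion at C3. This comes back to the route at 15, with the same configurations at C3 and C6.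

Step 8. E2 elimination of the β-branched secondary mesylate, or hydroxide attack at silicon, may outrun the intermolecular SN2 reaction. The fallback sets out from alcohol 12. It is converted (Tf2O, 2,6-lutidine, CH2Cl2, −78 °C) into the secondary triflate F1. F1 is used at once to alkylate 2-methoxyprop-2-yl hydroperoxide (CsOH·H2O, DMF, 0 °C) with inversion, giving the mixed peroxyketal F2. Brief treatment with AcOH/THF/H2O at rt removes the ketal as acetone and methanol and comes back to the route at hydroperoxide 14.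

Step 22. Addition of the hindered, semi-stabilised allylic ylide to the α-quaternary aldehyde may be slow, leaving time for base-induced fragmentation of the α-peroxy aldehyde or for reaction of the ylide at its γ-carbon. The fallback sets out from aldehyde 17 and uses enol triflate 31 directly. Aldehyde 17 is methylenated with the small, fast ylide Ph3P=CH2 (from Ph3PCH3Br and KN(SiMe3)2, THF, −78 °C) to the 6-vinyl-1,2-dioxane F4. Anti-Markovnikov hydroboration with 9-borabicyclo[3.3.1]nonane (THF, rt) gives the primary alkylborane F5. F5 is coupled with 31 in a B-alkyl Suzuki–Miyaura reaction (PdCl2(dppf), K3PO4, DMF/THF/H2O, rt). This comes back to the route at 37, and steps 19–21 and 23 are then not needed.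

Further compounds
F1 | step 8 | (2S,3S)-1-{[tert-butyl(diphenyl)silyl]oxy}-5-[(2R,3R)-3-({[tert-butyl(dimethyl)silyl]oxy}methyl)-2-methyloxiran-2-yl]-2-methylpentan-3-yl trifluoromethanesulfonate | CC(C)(C)[Si](C)(C)OC[C@H]1O[C@]1(C)CC[C@H](OS(=O)(=O)C(F)(F)F)[C@@H](C)CO[Si](c1ccccc1)(c1ccccc1)C(C)(C)C
F2 | step 8 | (3R)-2-methoxyprop-2-yl peroxyketal of 14 | CC(C)(C)[Si](C)(C)OC[C@H]1O[C@]1(C)CC[C@@H](OOC(C)(C)OC)[C@@H](C)CO[Si](c1ccccc1)(c1ccccc1)C(C)(C)C
F3 | step 9 | β-hydroxy tertiary hydroperoxide mesylate from perhydrolysis of 13 | CC(C)(C)[Si](C)(C)OC[C@@H](O)[C@@](C)(OO)CC[C@H](OS(C)(=O)=O)[C@@H](C)CO[Si](c1ccccc1)(c1ccccc1)C(C)(C)C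
F4 | step 22 | 6-vinyl-1,2-dioxane, C6 with methyl and ethenyl, C3 with (2S)-1-(TBDPS-oxy)propan-2-yl | C=C[C@]1(C)CC[C@H]([C@@H](C)CO[Si](c2ccccc2)(c2ccccc2)C(C)(C)C)OO1
F5 | step 22 | B-[2-(dioxan-6-yl)ethyl]-9-borabicyclo[3.3.1]nonane from F4 | C1CCC2CCCC1B2CC[C@]1(C)CC[C@H]([C@@H](C)CO[Si](c2ccccc2)(c2ccccc2)C(C)(C)C)OO1
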